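**Strategy.** Everything rests on cutting C11–C12, the bond from the last methylene of the C8–C11 chain to the secondary carbinol. In one operation the vinyl terminus of trienoate 11 becomes a C11 zinc nucleophile (hydroboration, boron–zinc exchange) that adds, under titanium bis-sulfonamide catalysis, to the carbonyl carbon of enal 14. This joins the halves and sets 12R by catalyst control. The step exploits the fact that C13 bears two one-carbon arms (C14 and the hydroxymethyl carbon), so that C12–C14 map onto a 2-(silyloxymethyl)acrolein. The precursors are a (2E,4Z)-dienoate with a remote vinyl group and this C4 enal; C13, the oxirane ring and the acid level follow.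

Key step: step 6

Remark on numbering: atoms are numbered along the C14 diacid chain (C1 = carboxyl of the enoate, C14 = carboxyl next to C13).
Remark on stereochemistry: the SMILES is read as 2E,4S,5R,7S,12R,13R; H-4 and the 5-methyl group are cis on the oxirane, which corresponds to syn oxygen transfer to a 4Z olefin.
Remark on reagents: Et2BH, Zn(CH2SiMe3)2, the bis-sulfonamide ligand and the ent-Shi ketone are taken as stock reagents.

Step 1
Reactants: 1 (R)-3-bromo-2-methylpropan-1-ol; 2 allylmagnesium chloride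
Product: 3 (S)-2-methylhex-5-en-1-ol
Conditions: 2 (3 equiv), Li2CuCl4 (3 mol %), THF, −78 °C to rt; aq NH4Cl
Reagents that add atoms: none
Why: Copper-catalysed sp3–sp3 cross-coupling of a Grignard reagent with a primary alkyl bromide (the first equivalent of 2 only forms the magnesium alkoxide) extends the chain without touching the stereocentre, whose descriptor changes from R to S by priority alone.

Step 2
Reactants: 3 (S)-2-methylhex-5-en-1-ol
Product: 4 (S)-6-bromo-5-methylhex-1-ene
Conditions: CBr4, PPh3, CH2Cl2, 0 °C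
Reagents that add atoms: carbon tetrabromide, BrC(Br)(Br)Br
Why: Appel reaction, an SN2 displacement of the primary oxyphosphonium ion by bromide that is remote from the stereocentre.

Step 3
Reactants: 4 (S)-6-bromo-5-methylhex-1-ene; 5 propyne; 6 methyl but-2-ynoate
Product: 11 methyl (2E,4Z,7S)-3,5,7-trimethylundeca-2,4,10-trienoate, via Grignard reagent 7 (not isolated), via alkylcopper 8 (not isolated), via alkenylcopper 9 (not isolated), via cuprated dienoate 10 (not isolated)
Conditions: Mg, Et2O, 35 °C; CuBr·SMe2, Et2O/Me2S, −45 °C; 5, −25 °C; 6, THF, −78 to −40 °C; MeOH then aq NH4Cl at −78 °C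
Reagents that add atoms: none
Why: Syn-carbocupration of propyne by the primary alkylcopper 8 (Normant carbocupration) puts C6 and copper cis and so fixes the 4Z olefin, and syn conjugate addition of alkenylcopper 9 to ynoate 6 followed by low-temperature protonation of 10 with retention gives the 2E olefin, the same stereochemical course as in the classical alkenylcuprate/propiolate route to (2E,4Z)-dienoates.

Step 4
Reactants: 12 2-methylidenepropane-1,3-diol
Product: 13 2-({[tri(propan-2-yl)silyl]oxy}methyl)prop-2-en-1-ol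
Conditions: NaH (1 equiv), THF, 0 °C; iPr3SiCl (1 equiv), rt
Reagents that add atoms: chlorotri(propan-2-yl)silane, CC(C)[Si](Cl)(C(C)C)C(C)C
Why: Monosilylation of a symmetric diol through its sparingly soluble monosodium alkoxide, which is silylated faster than it equilibrates to the dialkoxide.

Step 5
Reactants: 13 2-({[tri(propan-2-yl)silyl]oxy}methyl)prop-2-en-1-ol
Product: 14 2-({[tri(propan-2-yl)silyl]oxy}methyl)prop-2-enal
Conditions: MnO2, CH2Cl2, rt
Reagents that add atoms: none
Why: MnO2 oxidation of a primary allylic alcohol to the enal, a surface reaction selective for allylic carbinols and compatible with the silyl ether.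

Step 6
Reactants: 11 methyl (2E,4Z,7S)-3,5,7-trimethylundeca-2,4,10-trienoate; 14 2-({[tri(propan-2-yl)silyl]oxy}methyl)prop-2-enal
Product: 18 methyl (2E,4Z,7S,12R)-12-hydroxy-3,5,7-trimethyl-13-({[tri(propan-2-yl)silyl]oxy}methyl)tetradeca-2,4,13-trienoate, via alkyldiethylborane 15 (not isolated), via dialkylzinc 16 (not isolated), via mixed alkylzinc 17 (not isolated)
Conditions: 11 (1.7 equiv), Et2BH, Et2O, 0 °C to rt; Et2Zn (neat), 0 °C, volatiles removed in vacuo; Zn(CH2SiMe3)2; Ti(OiPr)4 (2 equiv), (1S,2S)-1,2-bis(trifluoromethanesulfonamido)cyclohexane (8 mol %), toluene, −20 °C, then 14; aq NH4Cl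
Reagents that add atoms: none
Why: The monosubstituted C10=C11 olefin of 11 is hydroborated anti-Markovnikov by Et2BH far faster than the trisubstituted, ester-conjugated olefins, boron–zinc exchange with Et2Zn and redistribution with Zn(CH2SiMe3)2 give the mixed reagent 17, and the titanium bis-sulfonamide complex transfers only the functional alkyl group to the carbonyl carbon of 14, forming C11–C12. The closest known reaction type is the catalytic enantioselective addition of functionalised diorganozincs (made by boron–zinc exchange) to aldehydes under Ti(OiPr)4/trans-1,2-bis(trifluoromethanesulfonamido)cyclohexane catalysis, for which α-substituted enals are good substrates. No ring is closed. The new stereocentre C12 is set by the catalyst alone: the (1S,2S) ligand should deliver the alkyl group to the Re face of the aldehyde (the (1R,2R) ligand is known to give Si-face addition), which gives 12R, and the remote C7 centre exerts no influence. The step needs chemoselectivity (terminal olefin over the dienoate in the hydroboration, 1,2- over 1,4-addition to the enal, aldehyde over methyl ester) and transfer of the chain in preference to the CH2SiMe3 group; these rest on the large rate difference in dialkylborane hydroboration, on titanium activation of the carbonyl oxygen and on the non-transferable nature of the silylmethyl ligand.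

Step 7
Reactants: 18 methyl (2E,4Z,7S,12R)-12-hydroxy-3,5,7-trimethyl-13-({[tri(propan-2-yl)silyl]oxy}methyl)tetradeca-2,4,13-trienoate
Product: 20 methyl (2E,4Z,7S,12R,13R)-12,14-dihydroxy-3,5,7-trimethyl-13-({[tri(propan-2-yl)silyl]oxy}methyl)tetradeca-2,4-dienoate, via bis-borane adduct 19 (not isolated)
Conditions: 9-BBN (3 equiv), THF, 0 °C to rt; 3 M aq NaOAc, 30% H2O2, 0 °C to rt
Reagents that add atoms: hydrogen peroxide, OO
Why: Substrate-controlled anti-selective hydroboration of the 1,1-disubstituted olefin of a secondary allylic alcohol with 9-BBN (1,2-induction by allylic strain: C12–H eclipses the C13=C14 bond and the bulky borane adds to C14 from the face opposite the C11 chain) followed by oxidation with retention should give the 12,13-anti diol with 13R, the trisubstituted ester-conjugated olefins reacting far more slowly.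

Step 8
Reactants: 20 methyl (2E,4Z,7S,12R,13R)-12,14-dihydroxy-3,5,7-trimethyl-13-({[tri(propan-2-yl)silyl]oxy}methyl)tetradeca-2,4-dienoate
Product: 21 methyl (2E,4S,5R,7S,12R,13R)-4,5-epoxy-12,14-dihydroxy-3,5,7-trimethyl-13-({[tri(propan-2-yl)silyl]oxy}methyl)tetradec-2-enoate
Conditions: ent-Shi ketone (1,2:4,5-di-O-isopropylidene-β-L-erythro-2,3-hexodiulo-2,6-pyranose, 30 mol %), Oxone (2KHSO5·KHSO4·K2SO4), K2CO3, Bu4NHSO4, MeCN/dimethoxymethane/aq borate–EDTA buffer (pH 10.5), 0 °C
Reagents that add atoms: potassium peroxymonosulfate KHSO5 (active salt of Oxone), [K+].[O-]S(=O)(=O)OO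
Why: Shi epoxidation, in which the chiral dioxirane transfers oxygen through a spiro transition state to the electron-richer trisubstituted C4=C5 olefin (the ester-conjugated C2=C3 bond is deactivated, as in the known monoepoxidation of conjugated dienoates), syn addition to the 4Z olefin keeps H-4 and the 5-methyl group cis, and the L-series ketone, mirror image of the catalyst that gives R,R-oxides from trans and trisubstituted olefins, should deliver the 4S,5R oxirane.

Step 9
Reactants: 21 methyl (2E,4S,5R,7S,12R,13R)-4,5-epoxy-12,14-dihydroxy-3,5,7-trimethyl-13-({[tri(propan-2-yl)silyl]oxy}methyl)tetradec-2-enoate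
Product: 23 1-methyl hydrogen (2E,4S,5R,7S,12R,13R)-4,5-epoxy-12-hydroxy-3,5,7-trimethyl-13-({[tri(propan-2-yl)silyl]oxy}methyl)tetradec-2-enedioate, via hydroxy aldehyde 22 (not isolated)
Conditions: TEMPO (10 mol %), NaClO2, NaOCl (2 mol %), MeCN/phosphate buffer (pH 6.7), 35 °C
Reagents that add atoms: sodium chlorite, [Na+].[O-]Cl=O
Why: TEMPO/NaOCl-catalysed NaClO2 oxidation in pH 6.7 buffer converts the primary C14 carbinol via aldehyde 22 into the carboxylic acid, while the oxoammonium ion leaves the secondary C12 hydroxyl untouched and the near-neutral medium spares the oxirane, the silyl ether and the C13 stereocentre.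

Step 10
Reactants: 23 1-methyl hydrogen (2E,4S,5R,7S,12R,13R)-4,5-epoxy-12-hydroxy-3,5,7-trimethyl-13-({[tri(propan-2-yl)silyl]oxy}methyl)tetradec-2-enedioate
Product: 25 (2E,4S,5R,7S,12R,13R)-4,5-epoxy-12-hydroxy-13-(hydroxymethyl)-3,5,7-trimethyltetradec-2-enedioic acid, via desilylated monoester 24 (not isolated)
Conditions: Bu4NF (TBAF), THF, 0 °C to rt; then LiOH, THF/MeOH/H2O, rt; 0.5 M HCl to pH 4, 0 °C
Reagents that add atoms: lithium hydroxide, [Li+].[OH-]
Why: Fluoride cleaves the primary silyl ether and LiOH then saponifies the conjugated methyl ester (BAc2) under conditions that vinyl oxiranes bearing ester groups are known to survive, careful acidification to pH 4 at 0 °C liberating the diacid without opening the oxirane and without affecting any stereocentre.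

**Compound list**

1 | (R)-3-bromo-2-methylpropan-1-ol | OC[C@@H](C)CBr | starting material
2 | allylmagnesium chloride | C=CC[Mg]Cl | starting material
3 | (S)-2-methylhex-5-en-1-ol | OC[C@@H](C)CCC=C | intermediate
4 | (S)-6-bromo-5-methylhex-1-ene | BrC[C@@H](C)CCC=C | intermediate
5 | propyne | CC#C | starting material
6 | methyl but-2-ynoate | CC#CC(=O)OC | starting material
7 | [(2S)-2-methylhex-5-en-1-yl]magnesium bromide | Br[Mg]C[C@@H](C)CCC=C | intermediate
8 | [(2S)-2-methylhex-5-en-1-yl]copper (as its MgBr2·SMe2 complex) | [Cu]C[C@@H](C)CCC=C | intermediate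
9 | [(1Z,4S)-2,4-dimethylocta-1,7-dien-1-yl]copper | [Cu]/C=C(/C)C[C@@H](C)CCC=C | intermediate
10 | methyl (2Z,4Z,7S)-2-cuprio-3,5,7-trimethylundeca-2,4,10-trienoate | COC(=O)/C([Cu])=C(\C)/C=C(/C)C[C@@H](C)CCC=C | intermediate
11 | methyl (2E,4Z,7S)-3,5,7-trimethylundeca-2,4,10-trienoate | COC(=O)/C=C(\C)/C=C(/C)C[C@@H](C)CCC=C | intermediate
12 | 2-methylidenepropane-1,3-diol | C=C(CO)CO | starting material
13 | 2-({[tri(propan-2-yl)silyl]oxy}methyl)prop-2-en-1-ol | C=C(CO)CO[Si](C(C)C)(C(C)C)C(C)C | intermediate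
14 | 2-({[tri(propan-2-yl)silyl]oxy}methyl)prop-2-enal | C=C(C=O)CO[Si](C(C)C)(C(C)C)C(C)C | intermediate
15 | methyl (2E,4Z,7S)-11-(diethylboranyl)-3,5,7-trimethylundeca-2,4-dienoate | COC(=O)/C=C(\C)/C=C(/C)C[C@@H](C)CCCCB(CC)CC | intermediate
16 | bis[(5S,7Z,9E)-11-methoxy-5,7,9-trimethyl-11-oxoundeca-7,9-dien-1-yl]zinc | COC(=O)/C=C(\C)/C=C(/C)C[C@@H](C)CCCC[Zn]CCCC[C@H](C)C/C(C)=C\C(C)=C\C(=O)OC | intermediate
17 | [(5S,7Z,9E)-11-methoxy-5,7,9-trimethyl-11-oxoundeca-7,9-dien-1-yl][(trimethylsilyl)methyl]zinc | COC(=O)/C=C(\C)/C=C(/C)C[C@@H](C)CCCC[Zn]C[Si](C)(C)C | intermediate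
18 | methyl (2E,4Z,7S,12R)-12-hydroxy-3,5,7-trimethyl-13-({[tri(propan-2-yl)silyl]oxy}methyl)tetradeca-2,4,13-trienoate | COC(=O)/C=C(\C)/C=C(/C)C[C@@H](C)CCCC[C@@H](O)C(=C)CO[Si](C(C)C)(C(C)C)C(C)C | intermediate
19 | methyl (2E,4Z,7S,12R,13R)-14-(9-borabicyclo[3.3.1]nonan-9-yl)-12-(9-borabicyclo[3.3.1]nonan-9-yloxy)-3,5,7-trimethyl-13-({[tri(propan-2-yl)silyl]oxy}methyl)tetradeca-2,4-dienoate | COC(=O)/C=C(\C)/C=C(/C)C[C@@H](C)CCCC[C@@H](OB1C2CCCC1CCC2)[C@@H](CO[Si](C(C)C)(C(C)C)C(C)C)CB1C2CCCC1CCC2 | intermediate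
20 | methyl (2E,4Z,7S,12R,13R)-12,14-dihydroxy-3,5,7-trimethyl-13-({[tri(propan-2-yl)silyl]oxy}methyl)tetradeca-2,4-dienoate | COC(=O)/C=C(\C)/C=C(/C)C[C@@H](C)CCCC[C@@H](O)[C@@H](CO[Si](C(C)C)(C(C)C)C(C)C)CO | intermediate
21 | methyl (2E,4S,5R,7S,12R,13R)-4,5-epoxy-12,14-dihydroxy-3,5,7-trimethyl-13-({[tri(propan-2-yl)silyl]oxy}methyl)tetradec-2-enoate | COC(=O)/C=C(\C)[C@@H]1O[C@]1(C)C[C@@H](C)CCCC[C@@H](O)[C@@H](CO[Si](C(C)C)(C(C)C)C(C)C)CO | intermediate
22 | methyl (2E,4S,5R,7S,12R,13R)-4,5-epoxy-12-hydroxy-3,5,7-trimethyl-14-oxo-13-({[tri(propan-2-yl)silyl]oxy}methyl)tetradec-2-enoate | COC(=O)/C=C(\C)[C@@H]1O[C@]1(C)C[C@@H](C)CCCC[C@@H](O)[C@@H](CO[Si](C(C)C)(C(C)C)C(C)C)C=O | intermediate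
23 | 1-methyl hydrogen (2E,4S,5R,7S,12R,13R)-4,5-epoxy-12-hydroxy-3,5,7-trimethyl-13-({[tri(propan-2-yl)silyl]oxy}methyl)tetradec-2-enedioate | COC(=O)/C=C(\C)[C@@H]1O[C@]1(C)C[C@@H](C)CCCC[C@@H](O)[C@@H](CO[Si](C(C)C)(C(C)C)C(C)C)C(=O)O | intermediate
24 | 1-methyl hydrogen (2E,4S,5R,7S,12R,13R)-4,5-epoxy-12-hydroxy-13-(hydroxymethyl)-3,5,7-trimethyltetradec-2-enedioate | COC(=O)/C=C(\C)[C@@H]1O[C@]1(C)C[C@@H](C)CCCC[C@@H](O)[C@@H](CO)C(=O)O | intermediate
25 | (2E,4S,5R,7S,12R,13R)-4,5-epoxy-12-hydroxy-13-(hydroxymethyl)-3,5,7-trimethyltetradec-2-enedioic acid (CNP0468463.1) | C/C(=C\C(=O)O)[C@@H]1O[C@]1(C)C[C@@H](C)CCCC[C@@H](O)[C@@H](CO)C(=O)O | target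

**Step count.** Total: 10 steps. Longest linear sequence: 8 steps (1, 2, 3, 6, 7, 8, 9, 10); steps 4 and 5 make the second fragment.

**Steps most likely to fail**

Step 6 (key step). The titanium catalyst may discriminate the faces of the α-branched, γ-silyloxy enal incompletely, so that C12 epimers form which cannot be separated from 18. The fallback sets out from 11 and 14 and comes back at 18. The coupling is run as in step 6 through 15–17 (if need be without the chiral ligand) and the product is taken on as the epimer mixture methyl (2E,4Z,7S,12RS)-12-hydroxy-3,5,7-trimethyl-13-({[tri(propan-2-yl)silyl]oxy}methyl)tetradeca-2,4,13-trienoate F1. Dess–Martin periodinane (NaHCO3, CH2Cl2) oxidises it to the enone methyl (2E,4Z,7S)-3,5,7-trimethyl-12-oxo-13-({[tri(propan-2-yl)silyl]oxy}methyl)tetradeca-2,4,13-trienoate F2. Corey–Bakshi–Shibata reduction ((S)-2-methyl-CBS-oxazaborolidine, catecholborane, toluene, −78 °C), with the branched alkenyl group as the large substituent, should then return 18 with 12R. The C11–C12 bond is still made by the same addition; only the source of the C12 configuration changes.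

Step 3. The alkenylcopper may add slowly to the β-methyl ynoate; on warming, the cuprated dienoate can equilibrate through its allenoate and erode the 2E geometry, and unreacted 9 is lost on protonation. The fallback sets out from alkenylcopper 9 (made from 4 and 5 as in step 3) and comes back at 11. Quenching 9 with iodine gives (1Z,4S)-1-iodo-2,4-dimethylocta-1,7-diene F3. Copper-catalysed syn-borylation of 6 (bis(pinacolato)diboron, CuCl, xantphos, NaOtBu, MeOH, THF) gives methyl (2Z)-3-(4,4,5,5-tetramethyl-1,3,2-dioxaborolan-2-yl)but-2-enoate F4. Suzuki–Miyaura coupling of F3 with F4 (PdCl2(dppf), aq K3PO4, THF, 50 °C) proceeds with retention at both olefins and should give 11.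

Step 10. Hydroxide may open or rearrange the γ,δ-epoxy enoate while the hindered, conjugated methyl ester is cleaved only slowly. The fallback sets out from 20 and comes back at 25; it removes the methyl ester before the oxirane exists. LiOH (THF/MeOH/H2O, 40 °C) converts 20 into (2E,4Z,7S,12R,13R)-12,14-dihydroxy-3,5,7-trimethyl-13-({[tri(propan-2-yl)silyl]oxy}methyl)tetradeca-2,4-dienoic acid F5. Shi epoxidation of its carboxylate with the ent-ketone gives (2E,4S,5R,7S,12R,13R)-4,5-epoxy-12,14-dihydroxy-3,5,7-trimethyl-13-({[tri(propan-2-yl)silyl]oxy}methyl)tetradec-2-enoic acid F6. TEMPO/NaOCl-catalysed NaClO2 oxidation passes through (2E,4S,5R,7S,12R,13R)-4,5-epoxy-12-hydroxy-3,5,7-trimethyl-14-oxo-13-({[tri(propan-2-yl)silyl]oxy}methyl)tetradec-2-enoic acid F7 to (2E,4S,5R,7S,12R,13R)-4,5-epoxy-12-hydroxy-3,5,7-trimethyl-13-({[tri(propan-2-yl)silyl]oxy}methyl)tetradec-2-enedioic acid F8. Bu4NF in THF then gives 25, so that no hydroxide step follows oxirane formation.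

Further compounds
F1 | step 6 | methyl (2E,4Z,7S,12RS)-12-hydroxy-3,5,7-trimethyl-13-({[tri(propan-2-yl)silyl]oxy}methyl)tetradeca-2,4,13-trienoate | COC(=O)/C=C(\C)/C=C(/C)C[C@@H](C)CCCCC(O)C(=C)CO[Si](C(C)C)(C(C)C)C(C)C
F2 | step 6 | methyl (2E,4Z,7S)-3,5,7-trimethyl-12-oxo-13-({[tri(propan-2-yl)silyl]oxy}methyl)tetradeca-2,4,13-trienoate | COC(=O)/C=C(\C)/C=C(/C)C[C@@H](C)CCCCC(=O)C(=C)CO[Si](C(C)C)(C(C)C)C(C)C
F3 | step 3 | (1Z,4S)-1-iodo-2,4-dimethylocta-1,7-diene | I/C=C(/C)C[C@@H](C)CCC=C
F4 | step 3 | methyl (2Z)-3-(4,4,5,5-tetramethyl-1,3,2-dioxaborolan-2-yl)but-2-enoate | COC(=O)/C=C(\C)B1OC(C)(C)C(C)(C)O1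
F5 | step 10 | (2E,4Z,7S,12R,13R)-12,14-dihydroxy-3,5,7-trimethyl-13-({[tri(propan-2-yl)silyl]oxy}methyl)tetradeca-2,4-dienoic acid | OC(=O)/C=C(\C)/C=C(/C)C[C@@H](C)CCCC[C@@H](O)[C@@H](CO[Si](C(C)C)(C(C)C)C(C)C)CO
F6 | step 10 | (2E,4S,5R,7S,12R,13R)-4,5-epoxy-12,14-dihydroxy-3,5,7-trimethyl-13-({[tri(propan-2-yl)silyl]oxy}methyl)tetradec-2-enoic acid | OC(=O)/C=C(\C)[C@@H]1O[C@]1(C)C[C@@H](C)CCCC[C@@H](O)[C@@H](CO[Si](C(C)C)(C(C)C)C(C)C)CO
F7 | step 10 | (2E,4S,5R,7S,12R,13R)-4,5-epoxy-12-hydroxy-3,5,7-trimethyl-14-oxo-13-({[tri(propan-2-yl)silyl]oxy}methyl)tetradec-2-enoic acid | OC(=O)/C=C(\C)[C@@H]1O[C@]1(C)C[C@@H](C)CCCC[C@@H](O)[C@@H](CO[Si](C(C)C)(C(C)C)C(C)C)C=O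
F8 | step 10 | (2E,4S,5R,7S,12R,13R)-4,5-epoxy-12-hydroxy-3,5,7-trimethyl-13-({[tri(propan-2-yl)silyl]oxy}methyl)tetradec-2-enedioic acid | OC(=O)/C=C(\C)[C@@H]1O[C@]1(C)C[C@@H](C)CCCC[C@@H](O)[C@@H](CO[Si](C(C)C)(C(C)C)C(C)C)C(=O)O
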